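**Retrosynthetic overview**
1. Numbering (daucane): ring A is C1 (angular CH3)–C2–C3–C4 (O, isopropyl)–C5; ring B is C1–C10–C9–C8 (CH3)–C7–C6 (OH)–C5; β is the face of the C1 methyl.
2. The strategy rests on ring B: the C6 carbinol and the C8–C9 epoxide are a latent cyclohepta-1,4-diene (C5=C6 and C8=C9 on either side of C7) attached to the quaternary fusion carbon C1.
3. Late stage, backwards: phenol release, C6-hydroxyl-directed epoxidation of C8=C9, acylation of the tertiary O4 with silyl-protected vanilloyl chloride, back to dauc-8-ene-4β,6α-diol; the diol comes from a C5=C6 silyl enol ether / C8 enoate by ester-to-methyl reduction, desilylation with ketonisation and O4-directed reduction.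
4. Key disconnection: C7–C8 and C1–C10 of ring B, made through a temporary cyclopropane C6–C7–C8 (2-siloxydiene plus vinylcarbenoid, then Cope ring expansion).
5. The siloxydiene comes from (S)-terpinen-4-ol (source of C4) by ozonolysis and aldol ring contraction; ring order: ring A, transient cyclopropane, ring B, epoxide.

Key step: step 10

Assumption: the DOSP catalysts are taken to induce the same absolute sense with the enol ether of 10 as with styrene, the S catalyst being taken to give the (1R,2S) cyclopropane from styrene and an aryldiazoacetate; read this way, Rh2(S-DOSP)4 gives the (1S,2R) cyclopropane 16, and Rh2(R-DOSP)4 is used in the same step if the sense proves reversed.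

**Route**

Step 1
Reactants: 1 (S)-(+)-terpinen-4-ol
Product: 2 (S)-terpinen-4-yl triethylsilyl ether
Conditions: TESOTf, 2,6-lutidine, CH2Cl2, 0 °C
Reagents that add atoms: triethylsilyl trifluoromethanesulfonate, CC[Si](CC)(CC)OS(=O)(=O)C(F)(F)F
Why: O-silylation of a tertiary alcohol needs the silyl triflate with a hindered pyridine base; the stereocentre (future C4) is not touched.

Step 2
Reactants: 2 (S)-terpinen-4-yl triethylsilyl ether
Product: 4 (S)-6-oxo-3-(propan-2-yl)-3-(triethylsilyloxy)heptanal, via secondary ozonide 3 (not isolated)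
Conditions: O3, CH2Cl2, −78 °C; then PPh3, −78 °C → rt
Reagents that add atoms: ozone, [O-][O+]=O
Why: Ozonolysis of the only alkene with reductive work-up opens the ring to the methyl ketone (future C1) and the aldehyde (future C6), the silyl ether preventing lactol formation.

Step 3
Reactants: 4 (S)-6-oxo-3-(propan-2-yl)-3-(triethylsilyloxy)heptanal
Product: 6 (R)-2-methyl-5-(propan-2-yl)-5-(triethylsilyloxy)cyclopent-1-ene-1-carbaldehyde, via aldol adduct 5 (not isolated)
Conditions: piperidine (0.2 equiv), AcOH (0.2 equiv), benzene, 70 °C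
Reagents that add atoms: none
Why: Amine-salt intramolecular aldol condensation, in which the enamine of the aldehyde adds to the methyl ketone in a 5-exo closure and water is lost to give the tetrasubstituted enal of ring A; the quaternary carbon keeps its geometry (the descriptor becomes R only because the CIP priorities change).

Step 4
Reactants: 6 (R)-2-methyl-5-(propan-2-yl)-5-(triethylsilyloxy)cyclopent-1-ene-1-carbaldehyde
Product: 7 1-[(R)-2-methyl-5-(propan-2-yl)-5-(triethylsilyloxy)cyclopent-1-en-1-yl]ethan-1-ol (both carbinol epimers)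
Conditions: MeMgBr, THF, −78 → 0 °C; then aq. NH4Cl
Reagents that add atoms: methylmagnesium bromide, C[Mg]Br
Why: Grignard 1,2-addition to the hindered enal brings in C7; the new carbinol centre is oxidised away in the next step.

Step 5
Reactants: 7 1-[(R)-2-methyl-5-(propan-2-yl)-5-(triethylsilyloxy)cyclopent-1-en-1-yl]ethan-1-ol
Product: 8 1-[(R)-2-methyl-5-(propan-2-yl)-5-(triethylsilyloxy)cyclopent-1-en-1-yl]ethan-1-one
Conditions: Dess–Martin periodinane, pyridine, CH2Cl2, 0 °C → rt
Reagents that add atoms: none
Why: Dess–Martin oxidation of the allylic secondary alcohol to the methyl ketone under buffered, non-acidic conditions that leave the tertiary silyl ether intact.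

Step 6
Reactants: 8 1-[(R)-2-methyl-5-(propan-2-yl)-5-(triethylsilyloxy)cyclopent-1-en-1-yl]ethan-1-one
Product: 10 (R)-tert-butyldimethylsilyl enol ether of 8 (2-siloxydiene C7=C6(OTBS)–C5=C1), via lithium enolate 9 (not isolated)
Conditions: LiN(i-Pr)2, THF, −78 °C; then TBSOTf, −78 °C; Et3N-buffered work-up
Reagents that add atoms: tert-butyldimethylsilyl trifluoromethanesulfonate, CC(C)(C)[Si](C)(C)OS(=O)(=O)C(F)(F)F
Why: Kinetic deprotonation of an enone occurs at the α' methyl group, and O-silylation of that enolate gives the cross-conjugated 2-siloxydiene rather than an extended dienol ether.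

Step 7
Reactants: 11 methyl acetoacetate
Product: 12 methyl 2-diazo-3-oxobutanoate
Conditions: 4-acetamidobenzenesulfonyl azide, Et3N, MeCN, 0 °C → rt
Reagents that add atoms: 4-acetamidobenzenesulfonyl azide, CC(=O)Nc1ccc(cc1)S(=O)(=O)N=[N+]=[N-]
Why: Regitz diazo transfer to the doubly activated methylene.

Step 8
Reactants: 12 methyl 2-diazo-3-oxobutanoate
Product: 13 methyl 2-diazo-3-hydroxybutanoate (racemic)
Conditions: NaBH4, MeOH, 0 °C
Reagents that add atoms: none
Why: Borohydride reduces the ketone chemoselectively, the diazo group and the ester being inert at 0 °C.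

Step 9
Reactants: 13 methyl 2-diazo-3-hydroxybutanoate
Product: 15 methyl 2-diazobut-3-enoate, via dichlorophosphate ester 14 (not isolated)
Conditions: POCl3, Et3N, CH2Cl2, 0 °C → rt; kept cold as a pentane solution and used the same day
Reagents that add atoms: none
Why: Dehydration by phosphorylation of the alcohol and amine-induced elimination gives the vinyldiazoacetate, which is used at once because it slowly electrocyclises to a pyrazole.

Step 10
Reactants: 10 2-siloxydiene; 15 methyl 2-diazobut-3-enoate (2 equiv, slow addition)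
Product: 17 methyl (1R,4R)-6-(tert-butyldimethylsilyloxy)-1β-methyl-4α-(propan-2-yl)-4β-(triethylsilyloxy)hydroazulene-5,8-diene-8-carboxylate (daucane locants: C5=C6 silyl enol ether and C8=C9 enoate), via cis-divinylcyclopropane 16 (not isolated)
Conditions: Rh2(S-DOSP)4 (1 mol %), hexanes, −40 °C → rt; then 60 °C until 16 is consumed
Reagents that add atoms: none
Why: The dirhodium tetraprolinate expels N2 from 15 to give a donor/acceptor vinylcarbenoid whose carbene carbon (C8) adds to the terminal, electron-rich enol ether alkene C6=C7 of 10, the tetrasubstituted C5=C1 alkene being too hindered to react. The cis-divinylcyclopropane 16 then undergoes a Cope rearrangement through the boat transition state, breaking C6–C8 and forming C1–C10; the closest known reaction type is the tandem cyclopropanation/Cope formal (4+3) cycloaddition of vinyldiazoacetates with dienes, including 1-vinyl-2-methylcycloalkenes that give methyl-bearing quaternary carbons. The three-membered ring closes by concerted asynchronous carbenoid [2+1] addition, and ring B closes by [3,3]-sigmatropic ring expansion driven by release of cyclopropane strain, so the net new bonds are C7–C8 and C1–C10. C6 and C8 of 16 are set by the chiral catalyst (face of the carbenoid) and by the usual preference that places the alkenyl substituent cis to the vinyl donor; C1 is set by the boat geometry, in which the cyclopentene must lie endo over the cyclopropane so that C10 bonds to the α face of C1 and the methyl ends syn to the C4 oxygen. The step needs site selectivity (secured by the substitution pattern of the diene), cis-divinyl geometry and one absolute sense relative to the remote C4 centre (both left to the catalyst), and cyclopropanation rather than attack at the vinylogous carbenoid terminus (favoured by the hydrocarbon solvent and low temperature).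

Step 11
Reactants: 17 hydroazulene dienyl ester
Product: 18 C8-hydroxymethyl diene (allylic alcohol; both silyl groups retained)
Conditions: i-Bu2AlH (2.5 equiv), CH2Cl2, −78 °C; Rochelle salt work-up
Reagents that add atoms: none
Why: Aluminium hydride 1,2-reduction of the conjugated ester to the primary allylic alcohol; the silyl enol ether and the silyl ether are inert.

Step 12
Reactants: 18 C8-hydroxymethyl diene
Product: 19 allylic methanesulfonate of 18 (used crude)
Conditions: MsCl, Et3N, CH2Cl2, −30 °C
Reagents that add atoms: methanesulfonyl chloride, CS(=O)(=O)Cl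
Why: Sulfonylation of the primary allylic alcohol under cold basic conditions that do not hydrolyse the enol ether.

Step 13
Reactants: 19 allylic methanesulfonate
Product: 20 (1R,4R)-6-(tert-butyldimethylsilyloxy)-1β,8-dimethyl-4α-(propan-2-yl)-4β-(triethylsilyloxy)hydroazulene-5,8-diene
Conditions: LiEt3BH, THF, −20 → 0 °C
Reagents that add atoms: none
Why: SN2 displacement of the primary allylic sulfonate by triethylborohydride gives the C8 methyl group with the C8=C9 alkene left in place.

Step 14
Reactants: 20 C8-methyl bis-silyl diene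
Product: 21 (1R,4R,5R)-4β-hydroxy-1β,8-dimethyl-4α-(propan-2-yl)hydroazulen-8-en-6-one (trans-fused, 5α-H)
Conditions: Bu4NF, AcOH (1:1), THF, 0 °C → rt
Reagents that add atoms: none
Why: Buffered fluoride cleaves both Si–O bonds and the freed enol ketonises; C5 is epimerisable and is expected to settle trans-fused (5α-H), where C6 lies anti to the C4 isopropyl group and the C4 hydroxyl can hydrogen-bond to the carbonyl, while the near-neutral medium is meant to suppress retro-aldol cleavage, dehydration and migration of the β,γ-alkene.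

Step 15
Reactants: 21 trans-fused 4β-hydroxy-6-ketone
Product: 22 (1R,4R,5S,6S)-dauc-8-ene-4β,6α-diol
Conditions: Me4NBH(OAc)3, MeCN/AcOH (1:1), −30 °C
Reagents that add atoms: none
Why: Hydroxyl-directed triacetoxyborohydride reduction, in which boron exchanges onto the C4 β-hydroxyl and delivers hydride through a six-membered transition state to the β face of C6=O, so that the new hydroxyl is α (anti-1,3-diol).

Step 16
Reactants: 22 dauc-8-ene-4β,6α-diol
Product: 23 6α-(triethylsilyloxy)dauc-8-en-4β-ol
Conditions: TESCl, imidazole, CH2Cl2, 0 °C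
Reagents that add atoms: chlorotriethylsilane, CC[Si](Cl)(CC)CC
Why: Silyl chloride with imidazole silylates the secondary hydroxyl only, the hindered tertiary C4 hydroxyl being unreactive under these conditions.

Step 17
Reactants: 24 vanillic acid
Product: 25 tert-butyldimethylsilyl 4-(tert-butyldimethylsilyloxy)-3-methoxybenzoate
Conditions: TBSCl (2.5 equiv), imidazole, DMF, rt
Reagents that add atoms: tert-butyldimethylsilyl chloride, CC(C)(C)[Si](C)(C)Cl
Why: Exhaustive silylation of the phenol and the carboxylic acid.

Step 18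
Reactants: 25 bis-silylated vanillic acid
Product: 26 4-(tert-butyldimethylsilyloxy)-3-methoxybenzoic acid
Conditions: AcOH/THF/H2O (3:1:1), rt
Reagents that add atoms: none
Why: A silyl ester hydrolyses far faster than an aryl silyl ether in mild aqueous acid, so only the acid is released.

Step 19
Reactants: 26 4-(tert-butyldimethylsilyloxy)-3-methoxybenzoic acid
Product: 27 4-(tert-butyldimethylsilyloxy)-3-methoxybenzoyl chloride
Conditions: (COCl)2, DMF (cat.), CH2Cl2, 0 °C → rt; volatiles removed, used crude
Reagents that add atoms: oxalyl chloride, O=C(Cl)C(=O)Cl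
Why: Acid chloride formation through the chloroiminium catalyst, mild enough for the aryl silyl ether.

Step 20
Reactants: 23 6α-(triethylsilyloxy)dauc-8-en-4β-ol; 27 acid chloride (1.5 equiv)
Product: 29 6α-(triethylsilyloxy)dauc-8-en-4β-yl 4-(tert-butyldimethylsilyloxy)-3-methoxybenzoate, via lithium alkoxide 28 (not isolated)
Conditions: n-BuLi (1.05 equiv), THF, −78 °C; then 27, DMAP (cat.), −78 °C → rt
Reagents that add atoms: none
Why: A hindered tertiary alcohol is acylated reliably only as its alkoxide, which attacks the aroyl chloride by addition–elimination; no other acidic or electrophilic site is present.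

Step 21
Reactants: 29 doubly silylated C4 vanillate
Product: 30 6α-hydroxydauc-8-en-4β-yl 4-(tert-butyldimethylsilyloxy)-3-methoxybenzoate
Conditions: PPTS, MeOH/CH2Cl2, 0 °C → rt
Reagents that add atoms: none
Why: Mild acid methanolysis removes the secondary alkyl triethylsilyl ether and leaves the acid-stable aryl silyl ether, which must stay on to protect the phenol from the oxidant of the next step.

Step 22
Reactants: 30 6α-hydroxy C4 vanillate
Product: 31 8α,9α-epoxy-6α-hydroxydaucan-4β-yl 4-(tert-butyldimethylsilyloxy)-3-methoxybenzoate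
Conditions: VO(acac)2 (5 mol %), t-BuOOH, CH2Cl2, 0 °C → rt
Reagents that add atoms: tert-butyl hydroperoxide, CC(C)(C)OO
Why: Vanadium-catalysed hydroxyl-directed epoxidation, in which the homoallylic C6 α-hydroxyl binds the vanadium peroxide and delivers oxygen to the α face of C8=C9 (also the face anti to the angular methyl), setting C8 (R) and C9 (S) syn to the hydroxyl.

Step 23
Reactants: 31 epoxy aryl silyl ether
Product: 32 CNP0315707.1, (1R,4R,5S,6S,8R,9S)-8α,9α-epoxy-6α-hydroxydaucan-4β-yl 4-hydroxy-3-methoxybenzoate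
Conditions: Bu4NF, AcOH (1:1), THF, 0 °C
Reagents that add atoms: none
Why: Fluoride cleaves the aryl silyl ether quickly, and the acetic acid buffer keeps the medium from promoting O4-to-O6 acyl migration or epoxide opening.

**Compound list**
1 | (S)-(+)-terpinen-4-ol | CC1=CC[C@](O)(C(C)C)CC1 | starting material
2 | (S)-terpinen-4-yl triethylsilyl ether | CC1=CC[C@](O[Si](CC)(CC)CC)(C(C)C)CC1 | intermediate
3 | secondary ozonide of 2 (1,2,4-trioxolane across the former alkene carbons) | CC12CC[C@@](O[Si](CC)(CC)CC)(C(C)C)CC(OO1)O2 | intermediate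
4 | (S)-6-oxo-3-(propan-2-yl)-3-(triethylsilyloxy)heptanal | O=CC[C@](O[Si](CC)(CC)CC)(C(C)C)CCC(C)=O | intermediate
5 | aldol adduct, 2-hydroxy-2-methyl-5-(propan-2-yl)-5-(triethylsilyloxy)cyclopentane-1-carbaldehyde (5R; epimers at the new centres) | CC1(O)CC[C@@](O[Si](CC)(CC)CC)(C(C)C)C1C=O | intermediate
6 | (R)-2-methyl-5-(propan-2-yl)-5-(triethylsilyloxy)cyclopent-1-ene-1-carbaldehyde | CC1=C(C=O)[C@](O[Si](CC)(CC)CC)(C(C)C)CC1 | intermediate
7 | 1-[(R)-2-methyl-5-(propan-2-yl)-5-(triethylsilyloxy)cyclopent-1-en-1-yl]ethan-1-ol (carbinol epimers) | CC(O)C1=C(C)CC[C@@]1(O[Si](CC)(CC)CC)C(C)C | intermediate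
8 | 1-[(R)-2-methyl-5-(propan-2-yl)-5-(triethylsilyloxy)cyclopent-1-en-1-yl]ethan-1-one | CC(=O)C1=C(C)CC[C@@]1(O[Si](CC)(CC)CC)C(C)C | intermediate
9 | lithium enolate of 8 (terminal, at C7) | C=C(O[Li])C1=C(C)CC[C@@]1(O[Si](CC)(CC)CC)C(C)C | intermediate
10 | 2-siloxydiene, tert-butyldimethylsilyl enol ether of 8 (R) | C=C(O[Si](C)(C)C(C)(C)C)C1=C(C)CC[C@@]1(O[Si](CC)(CC)CC)C(C)C | intermediate
11 | methyl acetoacetate | COC(=O)CC(C)=O | starting material
12 | methyl 2-diazo-3-oxobutanoate | COC(=O)C(=[N+]=[N-])C(C)=O | intermediate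
13 | methyl 2-diazo-3-hydroxybutanoate (racemic) | COC(=O)C(=[N+]=[N-])C(C)O | intermediate
14 | methyl 2-diazo-3-(dichlorophosphoryloxy)butanoate | COC(=O)C(=[N+]=[N-])C(C)OP(=O)(Cl)Cl | intermediate
15 | methyl 2-diazobut-3-enoate | C=CC(=[N+]=[N-])C(=O)OC | intermediate
16 | methyl (1S,2R)-2-(tert-butyldimethylsilyloxy)-2-[(R)-2-methyl-5-(propan-2-yl)-5-(triethylsilyloxy)cyclopent-1-en-1-yl]-1-vinylcyclopropane-1-carboxylate (vinyl and cyclopentenyl cis) | C=C[C@@]1(C(=O)OC)C[C@@]1(O[Si](C)(C)C(C)(C)C)C2=C(C)CC[C@@]2(O[Si](CC)(CC)CC)C(C)C | intermediate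
17 | methyl (1R,4R)-6-(tert-butyldimethylsilyloxy)-1β-methyl-4α-(propan-2-yl)-4β-(triethylsilyloxy)hydroazulene-5,8-diene-8-carboxylate (daucane locants) | COC(=O)C1=CC[C@@]2(C)CC[C@@](O[Si](CC)(CC)CC)(C(C)C)C2=C(O[Si](C)(C)C(C)(C)C)C1 | intermediate
18 | C8-hydroxymethyl analogue of 17 (allylic alcohol) | OCC1=CC[C@@]2(C)CC[C@@](O[Si](CC)(CC)CC)(C(C)C)C2=C(O[Si](C)(C)C(C)(C)C)C1 | intermediate
19 | allylic methanesulfonate of 18 | CS(=O)(=O)OCC1=CC[C@@]2(C)CC[C@@](O[Si](CC)(CC)CC)(C(C)C)C2=C(O[Si](C)(C)C(C)(C)C)C1 | intermediate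
20 | (1R,4R)-6-(tert-butyldimethylsilyloxy)-1β,8-dimethyl-4α-(propan-2-yl)-4β-(triethylsilyloxy)hydroazulene-5,8-diene | CC1=CC[C@@]2(C)CC[C@@](O[Si](CC)(CC)CC)(C(C)C)C2=C(O[Si](C)(C)C(C)(C)C)C1 | intermediate
21 | (1R,4R,5R)-4β-hydroxydauc-8-en-6-one (trans-fused, 5α-H) | CC1=CC[C@@]2(C)CC[C@@](O)(C(C)C)[C@@H]2C(=O)C1 | intermediate
22 | (1R,4R,5S,6S)-dauc-8-ene-4β,6α-diol | CC1=CC[C@@]2(C)CC[C@@](O)(C(C)C)[C@@H]2[C@@H](O)C1 | intermediate
23 | 6α-(triethylsilyloxy)dauc-8-en-4β-ol | CC1=CC[C@@]2(C)CC[C@@](O)(C(C)C)[C@@H]2[C@@H](O[Si](CC)(CC)CC)C1 | intermediate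
24 | vanillic acid | COc1cc(C(=O)O)ccc1O | starting material
25 | tert-butyldimethylsilyl 4-(tert-butyldimethylsilyloxy)-3-methoxybenzoate | COc1cc(C(=O)O[Si](C)(C)C(C)(C)C)ccc1O[Si](C)(C)C(C)(C)C | intermediate
26 | 4-(tert-butyldimethylsilyloxy)-3-methoxybenzoic acid | COc1cc(C(=O)O)ccc1O[Si](C)(C)C(C)(C)C | intermediate
27 | 4-(tert-butyldimethylsilyloxy)-3-methoxybenzoyl chloride | COc1cc(C(Cl)=O)ccc1O[Si](C)(C)C(C)(C)C | intermediate
28 | lithium C4 alkoxide of 23 | CC1=CC[C@@]2(C)CC[C@@](O[Li])(C(C)C)[C@@H]2[C@@H](O[Si](CC)(CC)CC)C1 | intermediate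
29 | 6α-(triethylsilyloxy)dauc-8-en-4β-yl 4-(tert-butyldimethylsilyloxy)-3-methoxybenzoate | COc1cc(C(=O)O[C@@]2(C(C)C)CC[C@]3(C)CC=C(C)C[C@H](O[Si](CC)(CC)CC)[C@H]32)ccc1O[Si](C)(C)C(C)(C)C | intermediate
30 | 6α-hydroxydauc-8-en-4β-yl 4-(tert-butyldimethylsilyloxy)-3-methoxybenzoate | COc1cc(C(=O)O[C@@]2(C(C)C)CC[C@]3(C)CC=C(C)C[C@H](O)[C@H]32)ccc1O[Si](C)(C)C(C)(C)C | intermediate
31 | 8α,9α-epoxy-6α-hydroxydaucan-4β-yl 4-(tert-butyldimethylsilyloxy)-3-methoxybenzoate | COc1cc(C(=O)O[C@@]2(C(C)C)CC[C@]3(C)C[C@@H]4O[C@]4(C)C[C@H](O)[C@H]32)ccc1O[Si](C)(C)C(C)(C)C | intermediate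
32 | CNP0315707.1, (1R,4R,5S,6S,8R,9S)-8α,9α-epoxy-6α-hydroxydaucan-4β-yl 4-hydroxy-3-methoxybenzoate | COc1cc(C(=O)O[C@@]2(C(C)C)CC[C@]3(C)C[C@@H]4O[C@]4(C)C[C@H](O)[C@H]32)ccc1O | target

**Totals**
Total step count: 23 (3 for the diazo ester, 3 for the acid chloride, 17 on the main line).
Longest linear sequence: 17 steps (steps 1–6, 10–16, 20–23).

**Steps most likely to fail**

Step 10. The cyclopropanation may go wrong in several ways. The carbenoid may be attacked at its vinylogous terminus by the very electron-rich enol ether. The siloxy group rather than the cyclopentenyl group may end cis to the vinyl group, giving a trans-divinylcyclopropane that rearranges only after thermal epimerisation, with loss of the stereochemical relay. The catalyst may be mismatched with the C4 centre, eroding the facial selectivity that fixes C1 (the C1 epimers are diastereomers and could be separated, at a cost in material). The Cope rearrangement may stall because the methyl group on the tetrasubstituted terminus points at the cyclopropane methylene in the boat.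

The fallback keeps the cyclopropanation/Cope construction of ring B but removes the enol ether from it and brings in the C6 oxygen afterwards. It sets out from aldehyde 6 and returns at diol 22:
- Wittig methylenation of 6 (Ph3P=CH2, THF, 0 °C) would give the vinyl diene (R)-1-vinyl-2-methyl-5-(propan-2-yl)-5-(triethylsilyloxy)cyclopentene F1.
- Its monosubstituted vinyl group is the best-behaved alkene class for the same Rh2(S-DOSP)4 reaction with 15; this should give the C6-unsubstituted hydroazulene dienyl ester F2.
- Hydroboration–oxidation (BH3·SMe2, THF, 0 °C; then NaBO3·4H2O) is expected to take the electron-rich C5=C6 alkene in preference to the conjugated C8=C9 and to add H and OH syn from the α face (anti to the angular methyl and the siloxy group), giving the 6α-hydroxy ester F3 with 5α-H.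
- i-Bu2AlH gives the diol F4.
- Selective sulfonylation of the primary allylic hydroxyl (MsCl, 2,4,6-collidine, CH2Cl2, −20 °C) gives the allylic methanesulfonate F5.
- LiEt3BH gives 4β-(triethylsilyloxy)dauc-8-en-6α-ol F6.
- Bu4NF in THF then frees the tertiary hydroxyl to give 22.

Step 14. The free tertiary β-hydroxy ketone may undergo retro-aldol opening of ring A or lose water to the enone, the β,γ-alkene may move into conjugation, and the ketonisation may leave C5 cis-fused.

The fallback never exposes the free aldol and replaces the directed reduction by reduction plus inversion. It sets out from 20 and returns at 22: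
- One equivalent of Bu4NF/AcOH in THF at −40 °C should cleave only the far more labile silyl enol ether, giving 4β-(triethylsilyloxy)dauc-8-en-6-one F7. Its protected oxygen cannot undergo retro-aldol cleavage, and its C5 centre can be equilibrated safely.
- NaBH4 with CeCl3 in MeOH at −40 °C should attack the open α face of the carbonyl to give the 6β-alcohol F8.
- Mitsunobu inversion (4-nitrobenzoic acid, PPh3, DIAD, toluene, 0 °C → rt), with the nucleophile arriving on the open α face, gives the 6α 4-nitrobenzoate F9.
- Bu4NF/AcOH removes the tertiary silyl ether to give the 4β-hydroxy 6α 4-nitrobenzoate F10.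
- K2CO3 in MeOH gives 22.

Step 20. Acylation of the very hindered tertiary alkoxide next to the isopropyl group may be too slow, and the strongly basic alkoxide may instead take the silyl group from O6 or attack the aryl silyl ether.

The fallback changes the acyl donor and the mode of activation: the neutral alcohol is acylated by a symmetric anhydride under magnesium bromide and amine dual activation, a method established for tertiary alcohols. It sets out from 23 and acid 26 and returns at 29:
- DCC in CH2Cl2 converts 26 into 4-(tert-butyldimethylsilyloxy)-3-methoxybenzoic anhydride F11.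
- 23 with F11 (3 equiv), MgBr2·OEt2 and i-Pr2NEt in CH2Cl2 at rt should give 29 without a free alkoxide ever being present.

**Further compounds**
F1 | step 10 | (R)-1-vinyl-2-methyl-5-(propan-2-yl)-5-(triethylsilyloxy)cyclopentene | C=CC1=C(C)CC[C@@]1(O[Si](CC)(CC)CC)C(C)C
F2 | step 10 | methyl (1R,4R)-1β-methyl-4α-(propan-2-yl)-4β-(triethylsilyloxy)hydroazulene-5,8-diene-8-carboxylate | COC(=O)C1=CC[C@@]2(C)CC[C@@](O[Si](CC)(CC)CC)(C(C)C)C2=CC1
F3 | step 10 | methyl 6α-hydroxy-1β-methyl-4α-(propan-2-yl)-4β-(triethylsilyloxy)hydroazulen-8-ene-8-carboxylate (5α-H) | COC(=O)C1=CC[C@@]2(C)CC[C@@](O[Si](CC)(CC)CC)(C(C)C)[C@@H]2[C@@H](O)C1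
F4 | step 10 | C8-hydroxymethyl 6α-ol, 4β-triethylsilyl ether | OCC1=CC[C@@]2(C)CC[C@@](O[Si](CC)(CC)CC)(C(C)C)[C@@H]2[C@@H](O)C1
F5 | step 10 | primary allylic methanesulfonate of F4 | CS(=O)(=O)OCC1=CC[C@@]2(C)CC[C@@](O[Si](CC)(CC)CC)(C(C)C)[C@@H]2[C@@H](O)C1
F6 | step 10 | 4β-(triethylsilyloxy)dauc-8-en-6α-ol | CC1=CC[C@@]2(C)CC[C@@](O[Si](CC)(CC)CC)(C(C)C)[C@@H]2[C@@H](O)C1
F7 | step 14 | 4β-(triethylsilyloxy)dauc-8-en-6-one (trans-fused) | CC1=CC[C@@]2(C)CC[C@@](O[Si](CC)(CC)CC)(C(C)C)[C@@H]2C(=O)C1
F8 | step 14 | 4β-(triethylsilyloxy)dauc-8-en-6β-ol | CC1=CC[C@@]2(C)CC[C@@](O[Si](CC)(CC)CC)(C(C)C)[C@@H]2[C@H](O)C1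
F9 | step 14 | 4β-(triethylsilyloxy)dauc-8-en-6α-yl 4-nitrobenzoate | CC1=CC[C@@]2(C)CC[C@@](O[Si](CC)(CC)CC)(C(C)C)[C@@H]2[C@@H](OC(=O)c3ccc(cc3)[N+](=O)[O-])C1
F10 | step 14 | 4β-hydroxydauc-8-en-6α-yl 4-nitrobenzoate | CC1=CC[C@@]2(C)CC[C@@](O)(C(C)C)[C@@H]2[C@@H](OC(=O)c3ccc(cc3)[N+](=O)[O-])C1
F11 | step 20 | 4-(tert-butyldimethylsilyloxy)-3-methoxybenzoic anhydride | COc1cc(ccc1O[Si](C)(C)C(C)(C)C)C(=O)OC(=O)c1ccc(O[Si](C)(C)C(C)(C)C)c(OC)c1
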